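(The readings stem from a simulated flask from invented constants; scatter was added.)

Count in one unit, the day spent at full Zc and at Friday's Zd, and ask how much reaction such a day buys.

in all of them: Za 32 mM; Zb 32 mM; Ze 0.80 mM

| charge | Zc | Zd | remark | time |
|---|---|---|---|---|
| Friday's | 80 mM | 3.4 mM | run made earlier |  |
| Saturday's | 80 mM | 7.6 mM | run made earlier |  |
| flask | 80.0 mM | 5.1 mM |  | 10 d |

| run | time / d | Zh / % | Zj / % |
|---|---|---|---|
| Friday's | 0.625 | 0.6 | 0.1 |
| Friday's | 1.04 | 3.5 | 2.0 |
| Friday's | 1.67 | 7.1 | 3.6 |
| Friday's | 3.00 | 9.3 | 6.1 |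
| Friday's | 5.00 | 14.6 | 9.6 |
| Friday's | 8.00 | 19.7 | 11.3 |
| Saturday's | 0.500 | 2.9 | 1.2 |
| Saturday's | 1.67 | 10.3 | 5.3 |
| Saturday's | 3.00 | 13.2 | 8.1 |
| Saturday's | 4.00 | 20.0 | 10.6 |
| Saturday's | 6.00 | 24.4 | 11.0 |
| Saturday's | 8.00 | 27.4 | 14.7 |

(each reading ± 1 percentage point)

- Zh and Zj together, in percent of the Za and Zb charged together, at 10 d
- excess of Zh over Zj in the product at 10 d
- whether the exchange between Za and Zb keeps pace with the reaction: how far the product's excess at 10 d gets from its value without exchange to its value with instant exchange (above 80% keeps pace, below 20% hardly takes part, else lags behind)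

- Zd is single-handed; Za and Zb are mirror images of each other, charged as a racemate, each of them at the stated concentration
- the earlier runs were read with a standard deviation of 1 percentage point
- an excess is the difference of the two amounts in percent of their sum
- an excess is below zero if the other one leads

My own reckoning:

1. Let x be the reacted fraction of Za and Zb together, and L = ln(1/(1−x)). I take one Zc per product and replace the falling Zc by its mean fraction z = 1 − x·(Za charge)/(Zc charge). Then L = w·t·z·√(Zd/Friday's Zd).
2. w matters. Saturday's run reached 42.1%, near where this flask should go, and there y, as a fraction of the charge, moves by 0.316 times the relative error on w.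
3. z counts the same per percent, but Saturday's z can serve for this flask.
4. This flask's 5.1 mM of Zd lies between the runs' 3.4 mM and 7.6 mM, so I interpolate, and an error in the order in Zd weighs less. Ze drops out of the comparison: its charge is 0.80 mM in the runs and the flask.
5. Now the number. Friday's last reading gives x = 31.0%, z = 0.876 and w = 0.0529 d⁻¹. Saturday's gives z = 0.832 and w = 0.0549 d⁻¹. The root of Zd brings them together. Their mean is the reduced rate, a pseudo-first-order constant at full Zc and Friday's Zd: 0.0539 d⁻¹.
6. For this flask that gives L = 0.549, so y = 42.3%.
7. To check the mean, take Friday's run at 5.00 d: it read 24.2%, and the reckoning gives 21.6%, which is lower. So I lean above my figure.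

The forecast differs: y 40% (36% to 45%), excess 28% (22% to 33%), and "keeps pace", on the ground that “The flat trend therefore suggests exchange mostly keeps up”.

The flask gives y 43.8%, excess 26.4%, and the exchange hardly takes part: it gets 10% of the way.

    Zc + Zd + Zb → Zd + Zj (k = 0.540 L² mol⁻² min⁻¹)
    2 Zd ⇌ Zf, settled at all times (K = 3400 L mol⁻¹)
    Zc + Zd + Za → Zd + Zh (k = 1.10 L² mol⁻² min⁻¹)
    Ze → Zg (k = 0.00160 min⁻¹)
    Za + Ze ⇌ Zb + Ze, rate k5*[Ze]*[Za] forward; the back reaction follows from the equilibrium constant (k = 0.870 L mol⁻¹ min⁻¹)

Read back, this y gives w = 0.0571 d⁻¹, higher than 0.0539 d⁻¹. In this flask y stands at 43.8% partly because of the pairing of Zd to Zf and partly because of the length of the run: without the pairing it is 86.8%. The forecast parts from the flask on pace. Ze has a half-life of 0.30 d and stands at 0% of its charge by 5.00 d. The run without that decay turns the answer and lifts the excess from 26.4% to 33.3%, so the decay is a part of the reason.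

In the neighbour flask with 1.3 mM of Zd, w and Friday's z give y = 25.3%. The computed y there is 26.2%.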